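## Retrosynthetic overview

1. Eudesmane numbering is used throughout: ring A = C1–C2–C3=C4–C5–C10, ring B = C5–C6–C7–C8–C9–C10, C14 = methyl on C10, C15 = CH2O on C4, C11–C13 = acrylate on C7.
2. Endgame disconnections: the aryl–alkenyl bond of the (Z)-p-coumarate (Suzuki coupling of a (Z)-3-iodoacrylate), the C15–O acyl bond, and the C15–O bond itself (allylic oxidation of methyl α-costate).
3. Enabling feature: ring A is a cyclohexene whose C3=C4 bond lies opposite the C1–C10 bond, so the bonds from the allylic carbons C2 and C5 to C1 and C10 (C1–C2 and C5–C10) are the two σ-bonds of a Diels–Alder retron. Cutting both opens rings A and B at once to an acyclic triene (diene C2=C3–C4=C5, dienophile C10=C1 bearing C14) whose only stereocenter is C7.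
4. That triene is (R)-limonene with its ring C=C bond cleaved: C5–C10, C14 and C11–C13 are the p-menthane carbons and C7 is the limonene stereocenter. The aldehyde end is extended by C4/C15/C3 (Wittig) and both carbonyls are methylenated (C2 and C1).
5. Ring order: the limonene ring is opened by ozonolysis (step 3); rings B and A are then closed together in one intramolecular Diels–Alder step, C5–C10 completing ring B and C1–C2 completing ring A.

Key step: step 6

## Route

Step 1
Reactants: 1 (R)-(+)-limonene
Product: 4 (4R)-p-mentha-1,8-dien-10-ol [2-[(1R)-4-methylcyclohex-3-en-1-yl]prop-2-en-1-ol], via 10-lithiolimonene 2 (not isolated), via dimethyl allylboronate 3 (not isolated)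
Conditions: n-BuLi, TMEDA, hexane, rt; then B(OMe)3, THF, −78 °C → rt; then H2O2, aq. NaOH, 0 °C
Reagents that add atoms: hydrogen peroxide, OO
Why: Allylic lithiation with n-BuLi·TMEDA deprotonates only the isopropenyl methyl group, and borylation/oxidation of the symmetric 2-substituted allyllithium gives the primary allylic alcohol without touching the ring stereocenter (the future C7).

Step 2
Reactants: 4 (4R)-p-mentha-1,8-dien-10-ol
Product: 6 methyl 2-[(1R)-4-methylcyclohex-3-en-1-yl]prop-2-enoate, via enal 5 (not isolated)
Conditions: MnO2, MeOH, 1,4-dimethyl-1,2,4-triazolium iodide (cat.), DBU, CH2Cl2, rt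
Reagents that add atoms: methanol, CO
Why: Tandem MnO2 allylic oxidation and N-heterocyclic-carbene oxidative esterification: the enal is intercepted by the carbene, the Breslow intermediate is oxidised by MnO2 to the acyl azolium, and methanol releases the methyl ester while the trisubstituted ring alkene is untouched.

Step 3
Reactants: 6 methyl 2-[(1R)-4-methylcyclohex-3-en-1-yl]prop-2-enoate
Product: 8 methyl (3R)-2-methylidene-6-oxo-3-(2-oxoethyl)heptanoate, via secondary ozonide 7 (not isolated)
Conditions: O3 (1 equiv), CH2Cl2, −78 °C; then PPh3, −78 °C → rt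
Reagents that add atoms: ozone, [O-][O+]=O
Why: Chemoselective ozonolysis (Criegee mechanism): the electron-rich trisubstituted ring alkene reacts far faster than the electron-poor acrylate, and reductive work-up opens the limonene ring to the keto aldehyde with the stereocenter intact.

Step 4
Reactants: 8 methyl (3R)-2-methylidene-6-oxo-3-(2-oxoethyl)heptanoate; 9 2-(triphenylphosphoranylidene)propanal
Product: 10 methyl (3R,5E)-6-methyl-2-methylidene-7-oxo-3-(3-oxobutyl)hept-5-enoate
Conditions: toluene, 90 °C
Reagents that add atoms: none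
Why: Wittig reaction with a stabilised formyl ylide olefinates only the aldehyde (not the methyl ketone or the ester) and gives the (E)-enal, which places C6 trans to the future vinyl group (cis to C15) as the cycloaddition requires.

Step 5
Reactants: 10 methyl (3R,5E)-6-methyl-2-methylidene-7-oxo-3-(3-oxobutyl)hept-5-enoate
Product: 11 methyl (3R,5E)-6-methyl-2-methylidene-3-(3-methylbut-3-en-1-yl)octa-5,7-dienoate
Conditions: Zn, CH2Br2, TiCl4 (reagent pre-formed in THF at 5 °C); then 10, CH2Cl2, 0 °C → rt
Reagents that add atoms: dibromomethane, BrCBr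
Why: Takai–Lombardo methylenation: the non-basic zinc/titanium methylene reagent converts both the enal and the methyl ketone carbonyls into C=CH2 without enolisation, ester attack or conjugate addition to the acrylate, and the C4=C5 geometry is retained.

Step 6
Reactants: 11 methyl (3R,5E)-6-methyl-2-methylidene-3-(3-methylbut-3-en-1-yl)octa-5,7-dienoate
Product: 12 methyl eudesma-3,11(13)-dien-12-oate (methyl α-costate) [methyl 2-[(2R,4aR,8aR)-4a,8-dimethyl-1,2,3,4,4a,5,6,8a-octahydronaphthalen-2-yl]prop-2-enoate]
Conditions: toluene (0.005 M), BHT (cat.), 200 °C, sealed tube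
Reagents that add atoms: none
Why: A concerted, asynchronous thermal [4+2] cycloaddition joins the (E)-diene C2=C3–C4=C5 to the unactivated 1,1-disubstituted alkene C10=C1, forming C1–C2 and C5–C10 suprafacially on both partners and leaving the C3=C4 double bond where the target has it. The closest known reaction type is the type 1 intramolecular Diels–Alder reaction of 1,7,9-decatrienes, including isopropenyl-type dienophiles that give angular-methyl octalins of the eudesmane family. Ring B closes through C5–C10 as the six-membered ring of the four-carbon tether C6–C9 (fused mode, the only one this tether allows), and ring A closes through C1–C2 as the new cyclohexene. C5 and C10 are set together: the trans ring fusion (H on C5 anti to the C14 methyl) comes from the transition state with the tether exo, favoured because the C15 methyl on C4 clashes with the C6 methylene in the cis-fused alternative, and both centres are placed relative to C7 by a chair-like tether with the C7 acrylate group equatorial, which puts the axial C14 methyl cis to the C7 substituent. The step needs ring-fusion and facial diastereoselectivity and chemoselectivity for the C10=C1 alkene over the acrylate; the (E)-diene geometry (C6 outside), the C15 substituent and the equatorial preference should secure the former, and the two-atom link between C5 and C11 (too short for an intramolecular cycloaddition) with high dilution and BHT should secure the latter. Minor diastereomers would be removed by chromatography on AgNO3-impregnated silica.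

Step 7
Reactants: 12 methyl α-costate
Product: 13 methyl 15-hydroxyeudesma-3,11(13)-dien-12-oate [methyl 2-[(2R,4aR,8aR)-8-(hydroxymethyl)-4a-methyl-1,2,3,4,4a,5,6,8a-octahydronaphthalen-2-yl]prop-2-enoate]
Conditions: SeO2 (cat.), t-BuOOH, salicylic acid (cat.), CH2Cl2, rt
Reagents that add atoms: tert-butyl hydroperoxide, CC(C)(C)OO (net source of the new oxygen, relayed by catalytic selenium dioxide, O=[Se]=O)
Why: Sharpless-type catalytic SeO2 allylic oxidation (ene reaction then [2,3]-sigmatropic shift) should attack the more substituted end of the C3=C4 bond and there the (E)-methyl group C15 in preference to the tertiary ring C5–H, while the electron-poor acrylate is inert; no stereocenter is formed.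

Step 8
Reactants: 13 methyl 15-hydroxyeudesma-3,11(13)-dien-12-oate; 14 (Z)-3-iodoacrylic acid
Product: 15 methyl 15-{[(2Z)-3-iodoprop-2-enoyl]oxy}eudesma-3,11(13)-dien-12-oate
Conditions: DCC, DMAP (cat.), CH2Cl2, −10 °C
Reagents that add atoms: none
Why: Steglich esterification: carbodiimide activation with catalytic DMAP at low temperature acylates the unhindered primary allylic alcohol and should keep the (Z)-iodoalkene geometry.

Step 9
Reactants: 15 methyl 15-{[(2Z)-3-iodoprop-2-enoyl]oxy}eudesma-3,11(13)-dien-12-oate; 16 4-hydroxyphenylboronic acid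
Product: 17 target, methyl 15-{[(2Z)-3-(4-hydroxyphenyl)prop-2-enoyl]oxy}eudesma-3,11(13)-dien-12-oate
Conditions: Pd(PPh3)4 (cat.), K3PO4, THF/H2O, rt
Reagents that add atoms: none
Why: Suzuki–Miyaura coupling: oxidative addition of zerovalent palladium to the alkenyl C–I bond, transmetalation and reductive elimination proceed with retention, so the (Z)-iodoacrylate should become the (Z)-p-coumarate with the free phenol tolerated, and this fast sequence should outrun ionisation of the hindered allylic ester.

## Compound list

1 | (R)-(+)-limonene | C=C(C)[C@@H]1CCC(C)=CC1 | starting material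
2 | 10-lithiolimonene, {2-[(1R)-4-methylcyclohex-3-en-1-yl]prop-2-en-1-yl}lithium | [Li]CC(=C)[C@@H]1CCC(C)=CC1 | intermediate
3 | dimethyl {2-[(1R)-4-methylcyclohex-3-en-1-yl]prop-2-en-1-yl}boronate | COB(OC)CC(=C)[C@@H]1CCC(C)=CC1 | intermediate
4 | (4R)-p-mentha-1,8-dien-10-ol, 2-[(1R)-4-methylcyclohex-3-en-1-yl]prop-2-en-1-ol | C=C(CO)[C@@H]1CCC(C)=CC1 | intermediate
5 | 2-[(1R)-4-methylcyclohex-3-en-1-yl]prop-2-enal | C=C(C=O)[C@@H]1CCC(C)=CC1 | intermediate
6 | methyl 2-[(1R)-4-methylcyclohex-3-en-1-yl]prop-2-enoate | C=C(C(=O)OC)[C@@H]1CCC(C)=CC1 | intermediate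
7 | secondary ozonide of 6, methyl 2-[(4R)-1-methyl-7,8,9-trioxabicyclo[4.2.1]nonan-4-yl]prop-2-enoate (both trioxolane epimers) | C=C(C(=O)OC)[C@@H]1CCC2(C)OOC(C1)O2 | intermediate
8 | methyl (3R)-2-methylidene-6-oxo-3-(2-oxoethyl)heptanoate | C=C(C(=O)OC)[C@@H](CC=O)CCC(C)=O | intermediate
9 | 2-(triphenylphosphoranylidene)propanal | CC(C=O)=P(c1ccccc1)(c1ccccc1)c1ccccc1 | starting material
10 | methyl (3R,5E)-6-methyl-2-methylidene-7-oxo-3-(3-oxobutyl)hept-5-enoate | C=C(C(=O)OC)[C@@H](C/C=C(\C)C=O)CCC(C)=O | intermediate
11 | methyl (3R,5E)-6-methyl-2-methylidene-3-(3-methylbut-3-en-1-yl)octa-5,7-dienoate | C=C(C(=O)OC)[C@@H](C/C=C(\C)C=C)CCC(C)=C | intermediate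
12 | methyl α-costate, methyl 2-[(2R,4aR,8aR)-4a,8-dimethyl-1,2,3,4,4a,5,6,8a-octahydronaphthalen-2-yl]prop-2-enoate | C=C(C(=O)OC)[C@@H]1CC[C@@]2(C)CCC=C(C)[C@@H]2C1 | intermediate
13 | methyl 15-hydroxy-α-costate, methyl 2-[(2R,4aR,8aR)-8-(hydroxymethyl)-4a-methyl-1,2,3,4,4a,5,6,8a-octahydronaphthalen-2-yl]prop-2-enoate | C=C(C(=O)OC)[C@@H]1CC[C@@]2(C)CCC=C(CO)[C@@H]2C1 | intermediate
14 | (Z)-3-iodoacrylic acid | OC(=O)/C=C\I | starting material
15 | methyl 2-[(2R,4aR,8aR)-8-({[(2Z)-3-iodoprop-2-enoyl]oxy}methyl)-4a-methyl-1,2,3,4,4a,5,6,8a-octahydronaphthalen-2-yl]prop-2-enoate | C=C(C(=O)OC)[C@@H]1CC[C@@]2(C)CCC=C(COC(=O)/C=C\I)[C@@H]2C1 | intermediate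
16 | 4-hydroxyphenylboronic acid | OB(O)c1ccc(O)cc1 | starting material
17 | methyl 2-[(2R,4aR,8aR)-8-({[(2Z)-3-(4-hydroxyphenyl)prop-2-enoyl]oxy}methyl)-4a-methyl-1,2,3,4,4a,5,6,8a-octahydronaphthalen-2-yl]prop-2-enoate | C=C(C(=O)OC)[C@@H]1CC[C@@]2(C)CCC=C(COC(=O)/C=C\c3ccc(O)cc3)[C@@H]2C1 | target

## Step count and risks

Total step count: 9. Longest linear sequence: 9 steps (1 → 17); compounds 9, 14 and 16 are purchased.

**Step 6 (intramolecular Diels–Alder reaction).** The unactivated cycloaddition may be slow enough at 200 °C for the acrylate to divert material. Possible channels are an ene reaction, oligomerisation, and a reversible Cope shift through the C4=C5–C6–C7–C11=C13 1,5-diene, which passes through an achiral isomer and would erode the configuration at C7. Ring-fusion and facial control may also be incomplete.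

Fallback: mask the acrylate before the cycloaddition. Setting out from triene 11, conjugate addition of thiophenol (PhSH, cat. Et3N, CH2Cl2, rt, dark) should give the sulfide-masked triene methyl (3R,5E)-6-methyl-3-(3-methylbut-3-en-1-yl)-2-[(phenylsulfanyl)methyl]octa-5,7-dienoate F1 (both C2 epimers), which has neither the electron-poor alkene nor the 1,5-diene. Its thermal cycloaddition (toluene, 200–220 °C, longer times now permitted) should give the decalin sulfide methyl 2-[(2R,4aS,8aR)-4a,8-dimethyl-1,2,3,4,4a,5,6,8a-octahydronaphthalen-2-yl]-3-(phenylsulfanyl)propanoate F2. Oxidation (NaIO4, MeOH/H2O, 0 °C) gives the sulfoxide methyl 2-[(2R,4aS,8aR)-4a,8-dimethyl-1,2,3,4,4a,5,6,8a-octahydronaphthalen-2-yl]-3-(phenylsulfinyl)propanoate F3, and thermal syn-elimination (toluene, 110 °C, CaCO3) regenerates the acrylate and comes back to the route at 12.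

**Step 7 (allylic oxidation).** Oxidation may go to the wrong allylic position (ring methylene C2 or the tertiary C5–H), or over-oxidise C15 to the enal.

Fallback: introduce the oxygen through the alkene instead of a C–H bond. Setting out from 12, epoxidation (mCPBA, NaHCO3, CH2Cl2, 0 °C; only the electron-rich C3=C4 bond reacts) gives the epoxide methyl 3,4-epoxyeudesm-11(13)-en-12-oate F4. Isomerisation with TMSOTf and 2,6-lutidine (toluene, −78 °C), then DBU, should open it toward the C15 methyl to the allylic silyl ether methyl 3-(trimethylsilyloxy)eudesma-4(15),11(13)-dien-12-oate F5. PPTS in MeOH gives the secondary allylic alcohol methyl 3-hydroxyeudesma-4(15),11(13)-dien-12-oate F6. A 1,3-transposition with Ph3SiOReO3 (cat., Et2O, 0 °C) moves the hydroxyl to C15 and the double bond into the ring, coming back at 13. The configuration at C3 (and the epoxide face) does not matter, since C3 becomes sp2 again.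

**Step 9 (Suzuki coupling).** The (Z)-alkene may isomerise to (E), the β-iodoacrylate may lose HI under base, or zerovalent palladium may ionise the allylic ester and divert it to allyl aryl ethers.

Fallback: build the (Z)-alkene by olefination without palladium. Setting out from 13, DCC/DMAP esterification with 2-(diphenoxyphosphoryl)acetic acid gives the phosphonoacetate methyl 15-{[2-(diphenoxyphosphoryl)acetyl]oxy}eudesma-3,11(13)-dien-12-oate F7. An Ando-type Z-selective Horner–Wadsworth–Emmons reaction with 4-[(tert-butyldimethylsilyl)oxy]benzaldehyde (NaH, THF, −78 °C) should give the silyl-protected coumarate methyl 15-{[(2Z)-3-{4-[(tert-butyldimethylsilyl)oxy]phenyl}prop-2-enoyl]oxy}eudesma-3,11(13)-dien-12-oate F8. HF·pyridine (THF, 0 °C) removes the silyl group and comes back at the target 17.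

## Further compounds

F1 | step 6 | methyl (3R,5E)-6-methyl-3-(3-methylbut-3-en-1-yl)-2-[(phenylsulfanyl)methyl]octa-5,7-dienoate (both C2 epimers) | COC(=O)C(CSc1ccccc1)[C@@H](C/C=C(\C)C=C)CCC(C)=C
F2 | step 6 | methyl 2-[(2R,4aS,8aR)-4a,8-dimethyl-1,2,3,4,4a,5,6,8a-octahydronaphthalen-2-yl]-3-(phenylsulfanyl)propanoate (both C2 epimers) | COC(=O)C(CSc1ccccc1)[C@@H]1CC[C@@]2(C)CCC=C(C)[C@@H]2C1
F3 | step 6 | methyl 2-[(2R,4aS,8aR)-4a,8-dimethyl-1,2,3,4,4a,5,6,8a-octahydronaphthalen-2-yl]-3-(phenylsulfinyl)propanoate (mixture at C2 and sulfur) | COC(=O)C(CS(=O)c1ccccc1)[C@@H]1CC[C@@]2(C)CCC=C(C)[C@@H]2C1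
F4 | step 7 | methyl 3,4-epoxyeudesm-11(13)-en-12-oate (epoxide face not decisive) | C=C(C(=O)OC)[C@@H]1CC[C@@]2(C)CCC3OC3(C)[C@@H]2C1
F5 | step 7 | methyl 3-(trimethylsilyloxy)eudesma-4(15),11(13)-dien-12-oate (C3 configuration not decisive) | C=C(C(=O)OC)[C@@H]1CC[C@@]2(C)CCC(O[Si](C)(C)C)C(=C)[C@@H]2C1
F6 | step 7 | methyl 3-hydroxyeudesma-4(15),11(13)-dien-12-oate (C3 configuration not decisive) | C=C(C(=O)OC)[C@@H]1CC[C@@]2(C)CCC(O)C(=C)[C@@H]2C1
F7 | step 9 | methyl 15-{[2-(diphenoxyphosphoryl)acetyl]oxy}eudesma-3,11(13)-dien-12-oate | C=C(C(=O)OC)[C@@H]1CC[C@@]2(C)CCC=C(COC(=O)CP(=O)(Oc3ccccc3)Oc3ccccc3)[C@@H]2C1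
F8 | step 9 | methyl 15-{[(2Z)-3-{4-[(tert-butyldimethylsilyl)oxy]phenyl}prop-2-enoyl]oxy}eudesma-3,11(13)-dien-12-oate | C=C(C(=O)OC)[C@@H]1CC[C@@]2(C)CCC=C(COC(=O)/C=C\c3ccc(O[Si](C)(C)C(C)(C)C)cc3)[C@@H]2C1
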